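## Structural features

The target is a diterpenoid acetate on a trans-fused bicyclo[8.1.0]undecene. The ten-membered carbocycle is numbered here C1 (quaternary), C2H2, C3H2, C4(CH3)=C5H, C6H(OAc), C7H2, C8(CH3)(OH), C9H, C10H, and its C9–C10 bond is bridged by the methylene C11. C1 also carries a methyl group and the chain C1'H2–C2'H2–C3'H(OOH)–C4'(CH3)=C5'H2.

Four stereocentres are contiguous (C1 R, C10 S, C9 S, C8 S). C6 (S) stands 1,3 to C8, and C3' (S) is too far from the ring to be controlled by it. The ring alkene is E and the cyclopropane is trans-1,2-disubstituted, so the ring has the shape and strain of an (E,E)-cyclodeca-1,6-diene.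

Three groups are fragile:
- The secondary allylic hydroperoxide is destroyed by boranes, phosphines, low-valent metals and base.
- The tertiary cyclopropyl carbinol at C8 ionises in acid.
- The allylic acetate is labile.

The real difficulty is the strained ten-membered ring together with a trans-cyclopropane wedged between two fully substituted carbons. At both C1 and C8 the substituents (CH3 against CH2) are too alike to steer a reagent to one face.

The key step exploits the C8(OH)–C9(–C10,–C11) array. It is the water-trapped form of a cyclopropylcarbinyl cation. The homoallyl form of that cation has C11 inside an eleven-membered ring, an E C8=C9 alkene and a leaving group on C10.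

## Logic of the disconnections

**C3'–OO (28 ⇒ 27 ⇒ 26 ⇒ 25 ⇒ 20 + 23).** The C3'–O bond is cut last, because the O–O bond survives none of the C–C bond-forming reagents and because C3' cannot be set from the ring. The cut is stereospecific: an SN2 inversion of a carbinol of opposite configuration. All reducing chemistry therefore comes before the peroxide. The forward step must hit C3' and not C5'. The peroxide must stay masked while the C6 silyl ether is exchanged for the acetate (25, 26, 27), and it must be unmasked without ionising C8–OH.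

**C4'–O and C5'–H (20 ⇒ 19).** The isopropenyl carbinol is traced back to a trisubstituted epoxide. The epoxide carries C3' from a reagent-controlled oxidation and is inert to boranes, palladium and aqueous base. It also removes a 1,1-disubstituted alkene that would compete in the hydroboration. The forward step must take a proton from a methyl group only and keep the C3'–O bond.

**C9–C10 and C8–O (19 ⇒ 18), the key disconnection.** Cutting the ring bond of the cyclopropane and the tertiary C–O bond opens the bicycle to a monocyclic eleven-membered (E,E)-diene with a sulfonate on C10. This removes the cyclopropane, the tertiary carbinol and two of the three contiguous centres C8, C9, C10. It leaves only a homoallylic carbinol centre and one alkene geometry. In one sentence: buffered hydrolysis of 18 contracts the eleven-membered ring to 19. The forward step must ionise C10–O with rear-side help from C8=C9 only, give the trans ring fusion, and be stopped at the kinetic carbinol.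

**C10–O activation and C3–C4 (18 ⇒ 17 ⇒ 15, through 16).** The ring is opened at the sp3–sp2 bond C3–C4, far from every stereocentre and between two unhindered carbons. The gain is an open chain with a vinyl group and an alkenyl iodide at its ends. The forward step needs a hydroboration that picks the vinyl group and a cross-coupling that closes an eleven-membered ring at high dilution.

**C1–C10 (15 ⇒ 13 + 3).** The quaternary carbon next to a carbinol and bearing a vinyl group is the retron of an allylboration by a γ,γ-disubstituted allylboronate. This one cut halves the molecule and sets C1 and C10 together. The relative configuration demands the Z boronate, and the absolute sense demands catalyst control, since C6 and C3' are remote.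

**C3–B and the epoxide oxygen (3 ⇒ 2 ⇒ 1).** Boron replaces an allylic acetate, and the epoxide comes from the distal alkene. The skeleton of 1 already holds C1, its methyl group, C2, C3 and the whole side chain. The steps must keep the Z geometry and oxidise only C3'=C4'.

**C4–I, C9–C11, C8–CH3 and C6–C7 (13 ⇒ 12 ⇒ 10 ⇒ 7 ⇒ 6 ⇒ 4).** Both E alkenes are traced to alkynes. C4=C5 comes from syn hydrometalation and iodination. C8=C9 comes from syn methylmetalation followed by a two-carbon electrophile that brings C11 and C10. The remaining diynol is cut at C6–C7 to 4 and a three-carbon nucleophile, which sets C6. The two alkynes must be told apart (terminal against internal).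

**O–O reagent (23 ⇒ 21).** The masked hydrogen peroxide is cut to a symmetrical alkene, ozone and an alcohol.

## Other disconnections considered

**Alternative 1:** the cut that comes to mind first is C5–C6. The forward key step is a Nozaki–Hiyama–Kishi closure (CrCl2, cat. NiCl2) of the seco iodo aldehyde A1, whose cyclopropane is installed earlier on the open chain by a reagent-controlled methylenation.
- The ten-membered ring, the hardest ring size, must be closed directly.
- The closure gives the C6 carbinol with no element that controls it.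
- The aldehyde of A1 is β-oxygenated at a tertiary centre and prone to elimination and retro-aldol loss.
- C8 has to be made in the open chain by addition to a cyclopropyl ketone, where CH3 and CH2 are not distinguished.
- The linear build-up of the cyclopropane, C8 and both chain ends costs more steps than the chosen route, in which the cyclopropane needs no step of its own.

**Alternative 2:** cut C9–C11 and C10–C11. The forward key step is a hydroxyl-directed Simmons–Smith methylenation of the ten-membered dienol A2.
- The precursor keeps the whole ring problem and four of the six stereocentres, so the gain in simplicity is small.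
- The C9=C10 alkene lies between two fully substituted carbons, while C4=C5 is more exposed.
- The face that the C8 alkoxide can reach depends on which planar-chiral ring conformer reacts.
- The tertiary, doubly activated C8 alcohol is apt to ionise at a Lewis-acidic zinc centre.

**Alternative 3:** cut C9–C10 and C9–C11. The forward key step is an intramolecular cyclopropanation of the vinyl group C10=C11 by the metal carbene from the diazoketone A3 (Rh2(OAc)4), which would close both rings at once. Methyl addition at C8 would follow.
- The carbene carbon C9 is only four atoms from C5, so five-membered closure onto the electron-rich C4=C5 should be much faster than ten-membered closure onto a neopentyl-type vinyl group.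
- Nothing in A3 enforces the trans fusion.
- C8 is left to a later, uncontrolled addition.
- The chosen step sets C8, C9 and C10 by one stereospecific mechanism.

Key step: step 11

Remark: the target locants C1–C11 and C1'–C5' are used for all intermediates. The sense of induction of the phosphoric acid catalysts is assigned from the accepted closed transition-state model. TBS = tert-butyldimethylsilyl, pin = pinacolato, TRIP = 3,3'-bis(2,4,6-triisopropylphenyl)-1,1'-binaphthyl-2,2'-diyl hydrogen phosphate, TMP = 2,2,6,6-tetramethylpiperidide.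

## Steps

Step 1
Reactants: 1 neryl acetate, (2Z)-3,7-dimethylocta-2,6-dien-1-yl acetate
Product: 2 (2Z)-5-[(2R)-3,3-dimethyloxiran-2-yl]-3-methylpent-2-en-1-yl acetate
Conditions: D-fructose-derived Shi ketone (30 mol%), Oxone, K2CO3, Bu4NHSO4, MeCN–CH2(OMe)2/aq. Na2B4O7 buffer, 0 °C
Reagents that add atoms: potassium peroxymonosulfate (active part of Oxone), [K+].[O-]S(=O)(=O)OO
Why: Shi epoxidation: the chiral dioxirane transfers oxygen to the electron-rich trisubstituted C3'=C4' alkene through a spiro transition state, which with the D-fructose-derived ketone gives the (R)-epoxide and so sets C3'. The C1=C2 alkene is Z and is deactivated by the allylic acetate, so it should be left.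

Step 2
Reactants: 2 (2Z)-5-[(2R)-3,3-dimethyloxiran-2-yl]-3-methylpent-2-en-1-yl acetate
Product: 3 2-{(2Z)-5-[(2R)-3,3-dimethyloxiran-2-yl]-3-methylpent-2-en-1-yl}-4,4,5,5-tetramethyl-1,3,2-dioxaborolane
Conditions: B2pin2, Pd2(dba)3 (2.5 mol%), DMSO, 50 °C
Reagents that add atoms: bis(pinacolato)diboron, CC1(C)OB(OC1(C)C)B1OC(C)(C)C(C)(C)O1
Why: Palladium-catalysed borylation of an allylic acetate (Miyaura type): ionisation to the π-allyl complex, transmetalation with B2pin2 and reductive elimination place boron on the primary terminus C3. The Z geometry should hold because syn–anti exchange would need a σ-bond from palladium to the fully substituted C1; the epoxide is not allylic and is inert to zerovalent palladium.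

Step 3
Reactants: 4 but-2-ynal
Product: 6 (4S)-hepta-1,5-diyn-4-ol, via pinacol borate ester 5 (not isolated)
Conditions: allenyl-B(pin), (S)-TRIP (5 mol%), 4 Å MS, toluene, −20 °C; aq. NaHCO3
Reagents that add atoms: allenylboronic acid pinacol ester, C=C=CB1OC(C)(C)C(C)(C)O1
Why: Phosphoric-acid-catalysed asymmetric propargylation of an aldehyde by an allenylboronate (SE2' through a closed six-membered transition state) forms C6–C7. The (S)-catalyst should shield the Re face, so that attack on the Si face sets C6 as S.

Step 4
Reactants: 6 (4S)-hepta-1,5-diyn-4-ol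
Product: 7 tert-butyl[(4S)-hepta-1,5-diyn-4-yloxy]dimethylsilane
Conditions: TBSCl, imidazole, DMF, rt
Reagents that add atoms: tert-butyldimethylsilyl chloride, CC(C)(C)[Si](C)(C)Cl
Why: Standard silylation of a secondary alcohol; the C6–O bond is untouched. The TBS ether withstands the aluminium, lithium, zirconium, boron and palladium reagents that follow.

Step 5
Reactants: 7 tert-butyl[(4S)-hepta-1,5-diyn-4-yloxy]dimethylsilane
Product: 10 (3E,6S)-6-[(tert-butyldimethylsilyl)oxy]-4-methylnon-3-en-7-yn-1-ol, via alkenyl(dimethyl)alane 8 (not isolated), via lithium alkenylaluminate 9 (not isolated)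
Conditions: Me3Al, Cp2ZrCl2 (25 mol%), CH2Cl2, 0 °C to rt; evaporate; n-BuLi, THF–hexane, −78 to 0 °C; oxirane, 0 °C to rt; aq. Rochelle salt
Reagents that add atoms: trimethylaluminium, C[Al](C)C; oxirane, C1CO1
Why: Negishi carboalumination: zirconium-catalysed syn addition of Me–Al to the terminal alkyne puts the methyl on C8 and aluminium on C9, which fixes the E geometry of C8=C9; the internal alkyne reacts far more slowly. The derived aluminate opens oxirane with retention of the alkene geometry and adds C11 and C10.

Step 6
Reactants: 10 (3E,6S)-6-[(tert-butyldimethylsilyl)oxy]-4-methylnon-3-en-7-yn-1-ol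
Product: 12 (3E,6S,7E)-6-[(tert-butyldimethylsilyl)oxy]-8-iodo-4-methylnona-3,7-dien-1-ol, via bis-zirconocene species 11 (not isolated)
Conditions: Cp2Zr(H)Cl (3 equiv), THF, rt to 40 °C; I2, 0 °C
Reagents that add atoms: iodine, II
Why: Hydrozirconation is a syn addition that places zirconium on C4, away from the branched C6, and iodinolysis goes with retention, so the iodide is E (I trans to C6). One equivalent of the hydride is used up by the free hydroxyl; the trisubstituted alkene does not react.

Step 7
Reactants: 12 (3E,6S,7E)-6-[(tert-butyldimethylsilyl)oxy]-8-iodo-4-methylnona-3,7-dien-1-ol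
Product: 13 (3E,6S,7E)-6-[(tert-butyldimethylsilyl)oxy]-8-iodo-4-methylnona-3,7-dienal
Conditions: Dess–Martin periodinane, NaHCO3, CH2Cl2, 0 °C
Reagents that add atoms: none
Why: Dess–Martin oxidation under buffered, non-basic conditions stops at the aldehyde and should leave the β,γ-alkene out of conjugation; 13 is used at once.

Step 8
Reactants: 13 (3E,6S,7E)-6-[(tert-butyldimethylsilyl)oxy]-8-iodo-4-methylnona-3,7-dienal; 3 2-{(2Z)-5-[(2R)-3,3-dimethyloxiran-2-yl]-3-methylpent-2-en-1-yl}-4,4,5,5-tetramethyl-1,3,2-dioxaborolane
Product: 15 (3S,4S,6E,9S,10E)-9-[(tert-butyldimethylsilyl)oxy]-3-{2-[(2R)-3,3-dimethyloxiran-2-yl]ethyl}-11-iodo-3,7-dimethyldodeca-1,6,10-trien-4-ol, via pinacol borate ester 14 (not isolated)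
Conditions: (R)-TRIP (10 mol%), 4 Å MS, toluene, −30 to 0 °C; aq. NaHCO3
Reagents that add atoms: none
Why: Allylboration of an aldehyde by a γ,γ-disubstituted allylboronate through a closed chair transition state forms C1–C10 with allyl transposition and leaves the vinyl group C2=C3 on C1. The Z geometry of 3 puts the methyl group (trans to CH2B) pseudo-equatorial and the chain pseudo-axial, which fixes C1 relative to C10 (OH anti to CH3 in the C11–C10–C1–C2 zigzag); the (R)-phosphoric acid directs attack to the Re face of 13 and so sets C10 as S and C1 in the sense of the target. The remote centres C6 and C3' have no say, so the control is by the catalyst.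

Step 9
Reactants: 15 (3S,4S,6E,9S,10E)-9-[(tert-butyldimethylsilyl)oxy]-3-{2-[(2R)-3,3-dimethyloxiran-2-yl]ethyl}-11-iodo-3,7-dimethyldodeca-1,6,10-trien-4-ol
Product: 17 (1S,3E,6S,7E,11R)-6-[(tert-butyldimethylsilyl)oxy]-11-{2-[(2R)-3,3-dimethyloxiran-2-yl]ethyl}-4,8,11-trimethylcycloundeca-3,7-dien-1-ol, via bis(9-BBN) derivative 16 (not isolated)
Conditions: 9-BBN-H (2.5 equiv), THF, rt to 40 °C; then slow addition to Pd(dppf)Cl2 (15 mol%), AsPh3, Cs2CO3, DMF–THF–H2O, 50 °C, 1 mM
Reagents that add atoms: none
Why: Hydroboration of the monosubstituted alkene by 9-BBN-H (boron on C3; the trisubstituted alkene, the alkenyl iodide and the epoxide are left, the hydroxyl is borinated for the time being) followed by intramolecular B-alkyl Suzuki–Miyaura coupling forms C3–C4 with retention of the E geometry and closes the eleven-membered ring. Both reacting carbons are unhindered (a primary borane and an alkenyl iodide), and slow addition at high dilution should favour ring closure; no stereocentre is formed.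

Step 10
Reactants: 17 (1S,3E,6S,7E,11R)-6-[(tert-butyldimethylsilyl)oxy]-11-{2-[(2R)-3,3-dimethyloxiran-2-yl]ethyl}-4,8,11-trimethylcycloundeca-3,7-dien-1-ol
Product: 18 (1S,3E,6S,7E,11R)-6-[(tert-butyldimethylsilyl)oxy]-11-{2-[(2R)-3,3-dimethyloxiran-2-yl]ethyl}-4,8,11-trimethylcycloundeca-3,7-dien-1-yl methanesulfonate
Conditions: MsCl, Et3N, CH2Cl2, −10 °C
Reagents that add atoms: methanesulfonyl chloride, CS(=O)(=O)Cl
Why: Sulfonylation through sulfene reaches even the neopentyl-type secondary alcohol, which is the only free hydroxyl; the C–O bond is not touched, so C10 stays S.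

Step 11
Reactants: 18 (1S,3E,6S,7E,11R)-6-[(tert-butyldimethylsilyl)oxy]-11-{2-[(2R)-3,3-dimethyloxiran-2-yl]ethyl}-4,8,11-trimethylcycloundeca-3,7-dien-1-yl methanesulfonate
Product: 19 (1S,2S,4S,5E,9R,10S)-4-[(tert-butyldimethylsilyl)oxy]-9-{2-[(2R)-3,3-dimethyloxiran-2-yl]ethyl}-2,6,9-trimethylbicyclo[8.1.0]undec-5-en-2-ol
Conditions: KHCO3, acetone–H2O (3:1), 50 °C
Reagents that add atoms: water, O
Why: Ionisation of the C10–O bond is assisted from the rear by the C8=C9 π bond (homoallyl to cyclopropylcarbinyl participation, the reaction type of the i-steroid rearrangement and of the solvolysis of 4-methylpent-3-enyl sulfonates), so that C9–C10 forms as the mesylate leaves and the charge arrives on the tertiary, cyclopropyl-stabilised C8, where water adds. The three-membered ring closes in a transannular 3-exo mode on C10, and this same bond turns the eleven-membered ring into the ten-membered one, so that no separate closure of the ten-membered ring is needed. C10 is set by inversion of the (S)-mesylate. C9 is set by the alkene face that can reach the rear of C10: the ring torsions C1–C10–C11–C9 and C10–C11–C9=C8 must have the same sign, because opposite signs would press the quaternary C1 against C8 in a syn-pentane contact, and equal signs mean the trans-cyclopropane. C8 is set by anti addition across the E alkene: C10 lies on the inner face, water enters from the outer, open face on the side of C11, and the E geometry translates this into the (8S,9S) pair. The E alkene of an eleven-membered ring holds its allylic ring bond C11–C10 nearly perpendicular to the alkene plane, which is the alignment that participation needs, and the mesylate points outwards, anti to C11–C9. The step needs C8=C9 to win over C4=C5, over migration of a C1 substituent and over proton loss: C8=C9 reaches C10 through a three-atom array and gives a tertiary cyclopropylcarbinyl cation, whereas C4=C5 is further away and is deactivated by the allylic silyloxy group. The hydrogen carbonate buffer keeps the medium neutral, so that the kinetic tertiary carbinol does not re-ionise and the epoxide and silyl ether survive.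

Step 12
Reactants: 19 (1S,2S,4S,5E,9R,10S)-4-[(tert-butyldimethylsilyl)oxy]-9-{2-[(2R)-3,3-dimethyloxiran-2-yl]ethyl}-2,6,9-trimethylbicyclo[8.1.0]undec-5-en-2-ol
Product: 20 (1S,2S,4S,5E,9R,10S)-4-[(tert-butyldimethylsilyl)oxy]-9-[(3R)-3-hydroxy-4-methylpent-4-en-1-yl]-2,6,9-trimethylbicyclo[8.1.0]undec-5-en-2-ol
Conditions: Et2AlCl, LiTMP (gives Et2Al(TMP)), toluene, 0 °C; aq. Rochelle salt
Reagents that add atoms: none
Why: Base-induced isomerisation of an epoxide to an allylic alcohol by a bulky aluminium amide: aluminium binds the oxygen and the amide removes a syn proton from the less hindered methyl group, so C4'–O breaks and C3'–O is kept with its R configuration. A second equivalent is taken up by the C8 hydroxyl as its aluminium alkoxide, which is not a leaving group.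

Step 13
Reactants: 21 2,3-dimethylbut-2-ene
Product: 23 2-methoxypropan-2-yl hydroperoxide, via acetone O-oxide 22 (not isolated)
Conditions: O3, MeOH–CH2Cl2, −78 °C
Reagents that add atoms: ozone, [O-][O+]=O; methanol, CO
Why: Ozonolysis in methanol: cycloreversion of the primary ozonide gives acetone and the carbonyl oxide 22, which adds methanol to give the hydroperoxy ketal 23. It is kept and used as a solution.

Step 14
Reactants: 20 (1S,2S,4S,5E,9R,10S)-4-[(tert-butyldimethylsilyl)oxy]-9-[(3R)-3-hydroxy-4-methylpent-4-en-1-yl]-2,6,9-trimethylbicyclo[8.1.0]undec-5-en-2-ol; 23 2-methoxypropan-2-yl hydroperoxide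
Product: 25 (1S,2S,4S,5E,9R,10S)-4-[(tert-butyldimethylsilyl)oxy]-9-{(3S)-3-[(2-methoxypropan-2-yl)peroxy]-4-methylpent-4-en-1-yl}-2,6,9-trimethylbicyclo[8.1.0]undec-5-en-2-ol, via allylic mesylate 24 (not isolated)
Conditions: Ms2O, Et3N, CH2Cl2, −40 °C; then 23, CsOH·H2O, DMF, −10 to 0 °C
Reagents that add atoms: none
Why: Displacement of a secondary sulfonate by a peroxide anion (SN2) inverts C3' from R to S; the α-effect nucleophile in DMF should prefer the activated allylic carbon. Methanesulfonic anhydride avoids chloride, the tertiary C8 hydroxyl is not sulfonylated at low temperature, and the ketal keeps the new peroxide from acting as an acid or a nucleophile.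

Step 15
Reactants: 25 (1S,2S,4S,5E,9R,10S)-4-[(tert-butyldimethylsilyl)oxy]-9-{(3S)-3-[(2-methoxypropan-2-yl)peroxy]-4-methylpent-4-en-1-yl}-2,6,9-trimethylbicyclo[8.1.0]undec-5-en-2-ol
Product: 26 (1S,2S,4S,5E,9R,10S)-9-{(3S)-3-[(2-methoxypropan-2-yl)peroxy]-4-methylpent-4-en-1-yl}-2,6,9-trimethylbicyclo[8.1.0]undec-5-ene-2,4-diol
Conditions: Bu4NF, AcOH (1:1), THF, rt
Reagents that add atoms: none
Why: Fluoride cleavage of the silyl ether; buffering with acetic acid keeps the medium near neutral, so that base-induced Kornblum–DeLaMare cleavage of the secondary peroxide and acid loss of the peroxy ketal are both avoided.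

Step 16
Reactants: 26 (1S,2S,4S,5E,9R,10S)-9-{(3S)-3-[(2-methoxypropan-2-yl)peroxy]-4-methylpent-4-en-1-yl}-2,6,9-trimethylbicyclo[8.1.0]undec-5-ene-2,4-diol
Product: 27 (1S,2S,4S,5E,9R,10S)-2-hydroxy-9-{(3S)-3-[(2-methoxypropan-2-yl)peroxy]-4-methylpent-4-en-1-yl}-2,6,9-trimethylbicyclo[8.1.0]undec-5-en-4-yl acetate
Conditions: Ac2O, pyridine, DMAP (cat.), CH2Cl2, 0 °C
Reagents that add atoms: acetic anhydride, CC(=O)OC(C)=O
Why: Acylation of the secondary allylic alcohol at C6; the tertiary cyclopropyl carbinol at C8 is too hindered to react under these conditions and the peroxide is masked.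

Step 17
Reactants: 27 (1S,2S,4S,5E,9R,10S)-2-hydroxy-9-{(3S)-3-[(2-methoxypropan-2-yl)peroxy]-4-methylpent-4-en-1-yl}-2,6,9-trimethylbicyclo[8.1.0]undec-5-en-4-yl acetate
Product: 28 (1S,2S,4S,5E,9R,10S)-9-[(3S)-3-hydroperoxy-4-methylpent-4-en-1-yl]-2-hydroxy-2,6,9-trimethylbicyclo[8.1.0]undec-5-en-4-yl acetate (target)
Conditions: AcOH–THF–H2O, 0 °C to rt
Reagents that add atoms: none
Why: Mild acid hydrolysis of the peroxy ketal, which is far more labile than an ordinary acetal, frees the hydroperoxide without breaking the C3'–O or the O–O bond. The medium is too weakly acidic to ionise the C8 carbinol or the allylic acetate.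

## Compound list

1 | neryl acetate | CC(C)=CCC/C(C)=C\COC(C)=O | starting material
2 | (2Z)-5-[(2R)-3,3-dimethyloxiran-2-yl]-3-methylpent-2-en-1-yl acetate | CC1(C)O[C@@H]1CC/C(C)=C\COC(C)=O | intermediate
3 | 2-{(2Z)-5-[(2R)-3,3-dimethyloxiran-2-yl]-3-methylpent-2-en-1-yl}-4,4,5,5-tetramethyl-1,3,2-dioxaborolane | CC1(C)O[C@@H]1CC/C(C)=C\CB1OC(C)(C)C(C)(C)O1 | intermediate
4 | but-2-ynal | CC#CC=O | starting material
5 | 2-[(4S)-hepta-1,5-diyn-4-yloxy]-4,4,5,5-tetramethyl-1,3,2-dioxaborolane | CC#C[C@@H](OB1OC(C)(C)C(C)(C)O1)CC#C | intermediate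
6 | (4S)-hepta-1,5-diyn-4-ol | CC#C[C@@H](O)CC#C | intermediate
7 | tert-butyl[(4S)-hepta-1,5-diyn-4-yloxy]dimethylsilane | CC#C[C@@H](O[Si](C)(C)C(C)(C)C)CC#C | intermediate
8 | [(1E,4S)-4-(TBS-oxy)-2-methylhept-1-en-5-yn-1-yl]dimethylalane | CC#C[C@@H](O[Si](C)(C)C(C)(C)C)C/C(C)=C/[Al](C)C | intermediate
9 | lithium butyl[(1E,4S)-4-(TBS-oxy)-2-methylhept-1-en-5-yn-1-yl]dimethylaluminate | [Li+].CC#C[C@@H](O[Si](C)(C)C(C)(C)C)C/C(C)=C/[Al-](C)(C)CCCC | intermediate
10 | (3E,6S)-6-(TBS-oxy)-4-methylnon-3-en-7-yn-1-ol | CC#C[C@@H](O[Si](C)(C)C(C)(C)C)C/C(C)=C/CCO | intermediate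
11 | C4-alkenyl, O-alkoxide bis[chloridobis(cyclopentadienyl)zirconium] derivative of 10 | Cl[Zr](C1C=CC=C1)(C1C=CC=C1)/C(C)=C/[C@@H](O[Si](C)(C)C(C)(C)C)C/C(C)=C/CCO[Zr](Cl)(C1C=CC=C1)C1C=CC=C1 | intermediate
12 | (3E,6S,7E)-6-(TBS-oxy)-8-iodo-4-methylnona-3,7-dien-1-ol | I/C(C)=C/[C@@H](O[Si](C)(C)C(C)(C)C)C/C(C)=C/CCO | intermediate
13 | (3E,6S,7E)-6-(TBS-oxy)-8-iodo-4-methylnona-3,7-dienal | I/C(C)=C/[C@@H](O[Si](C)(C)C(C)(C)C)C/C(C)=C/CC=O | intermediate
14 | pinacol borate ester of 15 (B on the C10 oxygen) | CC1(C)O[C@@H]1CC[C@@](C)(C=C)[C@@H](OB1OC(C)(C)C(C)(C)O1)C/C=C(\C)C[C@H](O[Si](C)(C)C(C)(C)C)/C=C(\C)I | intermediate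
15 | (3S,4S,6E,9S,10E)-9-(TBS-oxy)-3-{2-[(2R)-3,3-dimethyloxiran-2-yl]ethyl}-11-iodo-3,7-dimethyldodeca-1,6,10-trien-4-ol | CC1(C)O[C@@H]1CC[C@@](C)(C=C)[C@@H](O)C/C=C(\C)C[C@H](O[Si](C)(C)C(C)(C)C)/C=C(\C)I | intermediate
16 | C3-(9-BBN) borane and C10-O-(9-BBN) borinate of 15 | CC1(C)O[C@@H]1CC[C@@](C)(CCB1C2CCCC1CCC2)[C@@H](OB1C2CCCC1CCC2)C/C=C(\C)C[C@H](O[Si](C)(C)C(C)(C)C)/C=C(\C)I | intermediate
17 | (1S,3E,6S,7E,11R)-6-(TBS-oxy)-11-{2-[(2R)-3,3-dimethyloxiran-2-yl]ethyl}-4,8,11-trimethylcycloundeca-3,7-dien-1-ol | CC1(C)O[C@@H]1CC[C@@]2(C)CC/C(C)=C/[C@@H](O[Si](C)(C)C(C)(C)C)C/C(C)=C/C[C@@H]2O | intermediate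
18 | methanesulfonate of 17 | CC1(C)O[C@@H]1CC[C@@]2(C)CC/C(C)=C/[C@@H](O[Si](C)(C)C(C)(C)C)C/C(C)=C/C[C@@H]2OS(C)(=O)=O | intermediate
19 | (1S,2S,4S,5E,9R,10S)-4-(TBS-oxy)-9-{2-[(2R)-3,3-dimethyloxiran-2-yl]ethyl}-2,6,9-trimethylbicyclo[8.1.0]undec-5-en-2-ol | CC1(C)O[C@@H]1CC[C@@]2(C)CC/C(C)=C/[C@@H](O[Si](C)(C)C(C)(C)C)C[C@](C)(O)[C@H]3C[C@@H]32 | intermediate
20 | (1S,2S,4S,5E,9R,10S)-4-(TBS-oxy)-9-[(3R)-3-hydroxy-4-methylpent-4-en-1-yl]-2,6,9-trimethylbicyclo[8.1.0]undec-5-en-2-ol | C=C(C)[C@@H](CC[C@@]1(C)CC/C(C)=C/[C@@H](O[Si](C)(C)C(C)(C)C)C[C@](C)(O)[C@H]2C[C@@H]21)O | intermediate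
21 | 2,3-dimethylbut-2-ene | CC(C)=C(C)C | starting material
22 | acetone O-oxide | CC(C)=[O+][O-] | intermediate
23 | 2-methoxypropan-2-yl hydroperoxide | COC(C)(C)OO | intermediate
24 | (3'R)-methanesulfonate of 20 | C=C(C)[C@@H](CC[C@@]1(C)CC/C(C)=C/[C@@H](O[Si](C)(C)C(C)(C)C)C[C@](C)(O)[C@H]2C[C@@H]21)OS(C)(=O)=O | intermediate
25 | (3'S)-(2-methoxypropan-2-yl)peroxide, C6 TBS ether | C=C(C)[C@H](CC[C@@]1(C)CC/C(C)=C/[C@@H](O[Si](C)(C)C(C)(C)C)C[C@](C)(O)[C@H]2C[C@@H]21)OOC(C)(C)OC | intermediate
26 | (3'S)-(2-methoxypropan-2-yl)peroxide, C6,C8-diol | C=C(C)[C@H](CC[C@@]1(C)CC/C(C)=C/[C@@H](O)C[C@](C)(O)[C@H]2C[C@@H]21)OOC(C)(C)OC | intermediate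
27 | (3'S)-(2-methoxypropan-2-yl)peroxide, C6 acetate | C=C(C)[C@H](CC[C@@]1(C)CC/C(C)=C/[C@@H](OC(C)=O)C[C@](C)(O)[C@H]2C[C@@H]21)OOC(C)(C)OC | intermediate
28 | (1S,2S,4S,5E,9R,10S)-9-[(3S)-3-hydroperoxy-4-methylpent-4-en-1-yl]-2-hydroxy-2,6,9-trimethylbicyclo[8.1.0]undec-5-en-4-yl acetate | C=C(C)[C@H](CC[C@@]1(C)CC/C(C)=C/[C@@H](OC(C)=O)C[C@](C)(O)[C@H]2C[C@@H]21)OO | target

## Step count and least certain steps

Total step count: 17. Longest linear sequence: 14 steps (from 4 through steps 3–12 and 14–17). Steps 1–2 and step 13 are side branches.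

**Step 11 (key step).**
- What may go wrong: ionisation at the neopentyl-type C10 without help from C8=C9. That would lead to migration of a C1 substituent (Wagner–Meerwein), loss of a C11 proton, or transannular capture by C4=C5. This happens if the populated ring conformers do not place C9 behind the C10–O bond.
- Fallback: form the cyclopropane before the ring. It sets out from 15 and comes back at 19.
- 15 is mesylated (MsCl, Et3N) to the open-chain mesylate F1, which is hydrolysed under the conditions of step 11. In the open chain the only other π bonds are an electron-poor alkenyl iodide and a vinyl group that could give only a primary cation. Avoidance of the C1/C8 syn-pentane contact again favours the trans product, the open-chain cyclopropyl carbinol F2.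
- Hydroboration of the vinyl group of F2 with 9-BBN-H gives the B-alkyl borane F3. F3 closes the ten-membered ring at C3–C4 by B-alkyl Suzuki–Miyaura coupling and gives 19.

**Step 9.**
- What may go wrong: oligomerisation, protodeboronation and reduction of the alkenyl iodide. Transmetalation of the borane is slow at high dilution and the eleven-membered ring is strained.
- Fallback: separate the hydroboration from the ring closure and replace the two-electron transmetalation by a radical cross-electrophile closure. It sets out from 15 (through 16) and comes back at 17.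
- 16 is oxidised (NaBO3·4H2O) to the primary/secondary diol F4.
- The primary hydroxyl alone is turned into the primary iodide F5 (I2, PPh3, imidazole, 0 °C).
- F5 is cyclised by nickel-catalysed reductive coupling of the alkyl iodide with the alkenyl iodide (NiBr2·glyme, 4,4'-di-tert-butyl-2,2'-bipyridine, Mn, DMA, slow addition). This tolerates the free hydroxyl and needs no base.

**Step 8.**
- What may go wrong: poor facial selectivity and a slow reaction of the hindered Z boronate with an aliphatic aldehyde. With it may come acid-induced drift of the β,γ-alkene of 13 into conjugation, or opening of the epoxide.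
- Fallback: move the source of asymmetry from an acid catalyst to a chiral group bound to boron. It sets out from 2 and comes back at 15.
- 2 is borylated with B2(OH)4 (Pd2(dba)3, DMSO–MeOH) to the allylboronic acid F6.
- F6 is esterified with diisopropyl D-tartrate (MgSO4) to the tartrate allylboronate F7.
- F7 reacts with 13 in toluene at −78 °C without any acid, through the same chair and on the Re face, to give the tartrate borate ester F8. Hydrolysis of F8 gives 15.

**Step 14.**
- What may go wrong: attack of the peroxide anion at the terminal C5' (SN2'), ionisation of the allylic mesylate with loss of configuration, or elimination to a diene.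
- Fallback: bring in the O–O unit with singlet oxygen and give up reagent control at C3'. It sets out from 20 and comes back at 25.
- Reductive allylic transposition of 20 through the allylic diazene (Mitsunobu displacement with 2-nitrobenzenesulfonylhydrazide, PPh3, DEAD, −30 °C to rt) gives the prenyl compound F9.
- A Schenck ene reaction of F9 (O2, tetraphenylporphyrin, hν, CH2Cl2, 0 °C) gives, besides the tertiary regioisomer and the C3' epimer, the (3'S)-hydroperoxide F10. F10 has to be separated by chromatography.
- Ketalisation of F10 with 2-methoxypropene (cat. PPTS) gives 25.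

## Further compounds

F1 | step 11 | open-chain C10 mesylate of 15 | CC1(C)O[C@@H]1CC[C@@](C)(C=C)[C@@H](OS(C)(=O)=O)C/C=C(\C)C[C@H](O[Si](C)(C)C(C)(C)C)/C=C(\C)I
F2 | step 11 | open-chain trans-cyclopropyl carbinol (C1 vinyl, C4 iodide) | CC1(C)O[C@@H]1CC[C@@](C)(C=C)[C@H]2C[C@@H]2[C@@](C)(O)C[C@H](O[Si](C)(C)C(C)(C)C)/C=C(\C)I
F3 | step 11 | C3-(9-BBN) borane of F2 | CC1(C)O[C@@H]1CC[C@@](C)(CCB1C2CCCC1CCC2)[C@H]3C[C@@H]3[C@@](C)(O)C[C@H](O[Si](C)(C)C(C)(C)C)/C=C(\C)I
F4 | step 9 | C3,C10-diol from 16 | CC1(C)O[C@@H]1CC[C@@](C)(CCO)[C@@H](O)C/C=C(\C)C[C@H](O[Si](C)(C)C(C)(C)C)/C=C(\C)I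
F5 | step 9 | C3 primary iodide, C10 alcohol | CC1(C)O[C@@H]1CC[C@@](C)(CCI)[C@@H](O)C/C=C(\C)C[C@H](O[Si](C)(C)C(C)(C)C)/C=C(\C)I
F6 | step 8 | {(2Z)-5-[(2R)-3,3-dimethyloxiran-2-yl]-3-methylpent-2-en-1-yl}boronic acid | CC1(C)O[C@@H]1CC/C(C)=C\CB(O)O
F7 | step 8 | diisopropyl (4S,5S)-2-{(2Z)-5-[(2R)-3,3-dimethyloxiran-2-yl]-3-methylpent-2-en-1-yl}-1,3,2-dioxaborolane-4,5-dicarboxylate | CC1(C)O[C@@H]1CC/C(C)=C\CB1O[C@H](C(=O)OC(C)C)[C@@H](C(=O)OC(C)C)O1
F8 | step 8 | tartrate borate ester of 15 | CC1(C)O[C@@H]1CC[C@@](C)(C=C)[C@@H](OB1O[C@H](C(=O)OC(C)C)[C@@H](C(=O)OC(C)C)O1)C/C=C(\C)C[C@H](O[Si](C)(C)C(C)(C)C)/C=C(\C)I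
F9 | step 14 | 4-methylpent-3-enyl (prenyl-type) analogue of 20 | CC(C)=CCC[C@@]1(C)CC/C(C)=C/[C@@H](O[Si](C)(C)C(C)(C)C)C[C@](C)(O)[C@H]2C[C@@H]21
F10 | step 14 | (3'S)-hydroperoxide, C6 TBS ether | C=C(C)[C@H](CC[C@@]1(C)CC/C(C)=C/[C@@H](O[Si](C)(C)C(C)(C)C)C[C@](C)(O)[C@H]2C[C@@H]21)OO
A1 | alternative 1 | seco iodo aldehyde (C6 aldehyde, C5 E-alkenyl iodide, C8 triethylsilyl ether, trans-cyclopropane) | O=CC[C@](C)(O[Si](CC)(CC)CC)[C@H]1C[C@@H]1[C@@](C)(CC[C@H]2OC2(C)C)CC/C(C)=C/I
A2 | alternative 2 | ten-membered (4E,9E)-dienol (C8 carbinol, C9=C10 alkene) | C1C/C(C)=C/[C@@H](O[Si](C)(C)C(C)(C)C)C[C@](C)(O)/C=C/[C@@]1(C)CC[C@H]2OC2(C)C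
A3 | alternative 3 | open-chain C9 diazo C8 ketone with the C10=C11 vinyl group on C1 | [N-]=[N+]=CC(=O)C[C@H](O[Si](C)(C)C(C)(C)C)/C=C(\C)CC[C@@](C)(C=C)CC[C@H]1OC1(C)C
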